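The cis-2,5-disubstituted oxolane of the target (O, C9, C10, C11, C12; cembrane numbering), flanked by the oxygenated carbons C8 and C13, is read as a masked 7-oxanorbornene. A catalytic enantioselective Diels–Alder reaction between flat, achiral 2,4-dimethylfuran and an acrylate should form C9–C10 and C11–C12 in one operation, set both ring stereocentres cis and store C8 and C13 as the alkene. Decarboxylation and glycol cleavage then release a keto aldehyde, whose two carbonyl groups are extended by chelation-controlled additions; Shi epoxidation, epoxide-opening lactonisation and ring-closing metathesis complete the skeleton.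

Key step: step 1

Remarks
- Numbering (cembrane): C1 is the CH carrying the C15(=C17)–C16 lactone arm; C4 is the lactone O-bearing carbon (methyl C18); C5 and C13 carry the acetates; C8 is the tertiary carbinol (methyl C19); the oxolane is O–C9–C10–C11–C12 (methyl C20 on C12).
- Assumption: the sense of induction of the chiral catalysts (steps 1 and 13, and the fallbacks) is assigned by analogy with simple substrates; if it is found reversed, the antipodal catalyst is used without other change.
- Compounds 1, 2, 8 and 9 are taken as purchased (9 is the butenolide acetal of (+)-menthol).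

Step 1
Reactants: 1 2,4-dimethylfuran; 2 2,2,2-trifluoroethyl prop-2-enoate
Product: 3 2,2,2-trifluoroethyl (1S,2S,4S)-1,5-dimethyl-7-oxabicyclo[2.2.1]hept-5-ene-2-carboxylate (endo ester)
Conditions: (R)-oxazaborolidinium triflimide [from (R)-α,α-diphenylprolinol, o-tolylboroxine and Tf2NH] (20 mol %), 1 (3 equiv), CH2Cl2, −78 °C
Reagents that add atoms: none
Why: The protonated oxazaborolidine binds the ester carbonyl of 2, and the furan adds as the 4π component in a concerted but asynchronous [4+2] cycloaddition in which its most nucleophilic terminus (furan C5, future C9) bonds to the acrylate β-carbon (future C10) while the methyl-bearing terminus (furan C2, future C12) closes onto the α-carbon (future C11). The closest known reaction type is the chiral oxazaborolidinium-catalysed Diels–Alder reaction of furans with trifluoroethyl acrylate. Both rings of the 7-oxanorbornene, the oxolane O–C12–C11–C10–C9 and the cyclohexene C12–C11–C10–C9–C8=C13, are closed in the same suprafacial [4+2] event, so the two new bonds lie on one face of the furan and the later 2,5-substituents of the oxolane (C13 and C8) are necessarily cis. The absolute configuration at C12 and C9 is set by the catalyst, which shields one face of the bound acrylate, acting through the endo transition state; the stereocentre at C11 is temporary and is erased in step 3. The step needs regio-, endo- and enantioface selectivity under kinetic control; the two methyl groups of 1 polarise the diene in the same sense (largest coefficient at the free α-carbon), and −78 °C with immediate dihydroxylation in step 2 should suppress cycloreversion and Friedel–Crafts-type addition.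

Step 2
Reactants: 3 2,2,2-trifluoroethyl (1S,2S,4S)-1,5-dimethyl-7-oxabicyclo[2.2.1]hept-5-ene-2-carboxylate
Product: 5 (1R,2S,4S,5R,6S)-5,6-dihydroxy-1,5-dimethyl-7-oxabicyclo[2.2.1]heptane-2-carboxylic acid, via diol ester 4 (not isolated)
Conditions: OsO4 (2 mol %), NMO, acetone/H2O, 0 °C; then LiOH, THF/H2O, 0 °C; HCl to pH 3
Reagents that add atoms: osmium tetroxide (O=[Os](=O)(=O)=O); N-methylmorpholine N-oxide (C[N+]1([O-])CCOCC1); water (O); lithium hydroxide ([Li+].[OH-])
Why: Upjohn dihydroxylation should occur on the exo face of the strained C8=C13 alkene, anti to the endo ester, which removes the cycloreversion liability, and the activated trifluoroethyl ester is then saponified under mild conditions; the two carbinol centres are temporary.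

Step 3
Reactants: 5 (1R,2S,4S,5R,6S)-5,6-dihydroxy-1,5-dimethyl-7-oxabicyclo[2.2.1]heptane-2-carboxylic acid
Product: 6 (1R,2S,3R,4S)-1,3-dimethyl-7-oxabicyclo[2.2.1]heptane-2,3-diol
Conditions: 9-mesityl-10-phenylacridinium tetrafluoroborate (5 mol %), (PhS)2 (10 mol %), i-Pr2NEt (20 mol %), CF3CH2OH, blue LEDs, 25 °C
Reagents that add atoms: none
Why: Acridinium photoredox hydrodecarboxylation oxidises the carboxylate, CO2 is lost and the secondary C11 radical, which after step 2 has no alkene to attack, takes a hydrogen atom from thiophenol, so only the temporary stereocentre is affected.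

Step 4
Reactants: 6 (1R,2S,3R,4S)-1,3-dimethyl-7-oxabicyclo[2.2.1]heptane-2,3-diol
Product: 7 (2R,5S)-5-acetyl-2-methyloxolane-2-carbaldehyde
Conditions: NaIO4, THF/pH 7 buffer, 0 → 25 °C; used crude at once
Reagents that add atoms: none
Why: Malaprade glycol cleavage of the cis-exo diol under neutral conditions should open the C8–C13 bond to the C13 aldehyde and the C8 methyl ketone on one face of the oxolane without epimerising C9.

Step 5
Reactants: 8 (4-bromobut-1-yn-1-yl)trimethylsilane; 9 (5S)-5-{[(1S,2R,5S)-5-methyl-2-(propan-2-yl)cyclohexyl]oxy}furan-2(5H)-one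
Product: 11 (4S,5S)-5-{[(1S,2R,5S)-5-methyl-2-(propan-2-yl)cyclohexyl]oxy}-4-[4-(trimethylsilyl)but-3-yn-1-yl]oxolan-2-one, via Grignard reagent 10 (not isolated)
Conditions: Mg, THF, 25 °C; then CuI (10 mol %), 9, THF, −78 → −40 °C; aq. NH4Cl
Reagents that add atoms: none
Why: Copper-catalysed conjugate addition of the Grignard reagent to the γ-alkoxybutenolide should take place anti to the menthyloxy group (auxiliary control), which sets C1 with the trans-4,5 arrangement.

Step 6
Reactants: 11 (4S,5S)-5-menthyloxy-4-[4-(trimethylsilyl)but-3-yn-1-yl]oxolan-2-one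
Product: 13 (4S)-4-(but-3-yn-1-yl)oxolan-2-one, via hydroxy carboxylate 12 (not isolated)
Conditions: NaBH4, KOH, MeOH/H2O, 0 → 25 °C; then 2 M HCl, 25 °C
Reagents that add atoms: potassium hydroxide ([K+].[OH-])
Why: Hydroxide opens the acyloxy acetal to the potassium carboxylate and the free aldehyde, which borohydride reduces as it forms so that C1 is not enolised, hydroxide also cleaves the alkynyl C–Si bond, and acidification relactonises the hydroxy acid with loss of either carboxyl oxygen, so that the hydroxide oxygen can remain as the lactone carbonyl oxygen (reductive auxiliary removal, lactonisation).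

Step 7
Reactants: 13 (4S)-4-(but-3-yn-1-yl)oxolan-2-one
Product: 15 (4S)-4-[(3E)-4-iodo-3-methylbut-3-en-1-yl]oxolan-2-one, via alkenylalane 14 (not isolated)
Conditions: AlMe3 (3 equiv), Cp2ZrCl2 (20 mol %), H2O (1 equiv), CH2Cl2, −23 °C; then I2, THF, −23 → 0 °C
Reagents that add atoms: trimethylaluminium (C[Al](C)C); iodine (II)
Why: Zirconium-catalysed, water-accelerated Negishi carboalumination adds methyl and aluminium syn across the terminal alkyne with methyl at the internal carbon, and iodinolysis with retention should give the E-configured 2-methyl-1-iodoalkene while the lactone is inert at −23 °C.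

Step 8
Reactants: 15 (4S)-4-[(3E)-4-iodo-3-methylbut-3-en-1-yl]oxolan-2-one
Product: 17 methyl (3S,6E)-7-iodo-3-(iodomethyl)-6-methylhept-6-enoate, via silyl ester 16 (not isolated)
Conditions: TMSI, CH2Cl2, 25 °C; then MeOH, 25 °C
Reagents that add atoms: iodotrimethylsilane (C[Si](C)(C)I); methanol (CO)
Why: Iodotrimethylsilane silylates the lactone carbonyl and iodide opens the ring by SN2 attack at the O–CH2 carbon (C14), after which methanol converts the silyl ester into the methyl ester (lactone ring opening, Fischer esterification) without touching C1.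

Step 9
Reactants: 17 methyl (3S,6E)-7-iodo-3-(iodomethyl)-6-methylhept-6-enoate
Product: 18 methyl (3S,6E)-3-(iodomethyl)-6-methylnona-6,8-dienoate
Conditions: tributyl(vinyl)stannane, Pd2(dba)3 (2.5 mol %), AsPh3 (20 mol %), CuI (10 mol %), NMP, 25 °C
Reagents that add atoms: tributyl(ethenyl)stannane (C=C[Sn](CCCC)(CCCC)CCCC)
Why: Stille coupling, in which zerovalent palladium inserts into the alkenyl C–I bond much faster than into the β-branched primary alkyl C–I bond and the E geometry is retained.

Step 10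
Reactants: 18 methyl (3S,6E)-3-(iodomethyl)-6-methylnona-6,8-dienoate; 7 (2R,5S)-5-acetyl-2-methyloxolane-2-carbaldehyde
Product: 20 methyl (3R,6E)-3-{(2R)-2-[(2R,5S)-5-acetyl-2-methyloxolan-2-yl]-2-hydroxyethyl}-6-methylnona-6,8-dienoate, via alkylzinc iodide 19 (not isolated)
Conditions: Zn dust, LiCl, THF, 25 °C; then 7, MgBr2·OEt2, THF/CH2Cl2, −30 → 0 °C; aq. NH4Cl at 0 °C
Reagents that add atoms: none
Why: Direct zinc insertion into the primary C–I bond gives an ester-tolerant alkylzinc iodide whose magnesium-salt-promoted addition is selective for the aldehyde over the ketone and the ester, and with MgBr2 bridging the aldehyde oxygen and the oxolane oxygen (Cram chelate) the nucleophile should attack the methyl-bearing face anti to ring carbon C11 and the cis acetyl group, giving 13R.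

Step 11
Reactants: 20 methyl (3R,6E)-3-{(2R)-2-[(2R,5S)-5-acetyl-2-methyloxolan-2-yl]-2-hydroxyethyl}-6-methylnona-6,8-dienoate
Product: 21 the 13-O-tert-butyldimethylsilyl ether of 20
Conditions: TBSOTf, 2,6-lutidine, CH2Cl2, −78 °C
Reagents that add atoms: tert-butyldimethylsilyl trifluoromethanesulfonate (CC(C)(C)[Si](C)(C)OS(=O)(=O)C(F)(F)F)
Why: Silylation of the hindered secondary alcohol with the silyl triflate caps O13 so that it can neither lactonise onto C16 (δ-lactone) nor form a hemiketal with the C8 ketone.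

Step 12
Reactants: 21 the 13-O-tert-butyldimethylsilyl ether of 20
Product: 22 methyl (3R,6E)-3-{(2R)-2-[(tert-butyldimethylsilyl)oxy]-2-[(2R,5S)-5-[(2S)-2-hydroxybut-3-en-2-yl]-2-methyloxolan-2-yl]ethyl}-6-methylnona-6,8-dienoate
Conditions: CH2=CHMgBr, MgBr2·OEt2, CH2Cl2/THF, −78 °C
Reagents that add atoms: vinylmagnesium bromide (C=C[Mg]Br)
Why: Chelation-controlled Grignard addition, in which magnesium bridges the ketone oxygen and the oxolane oxygen and the vinyl group attacks the face anti to ring carbon C10 (Cram chelate model) to give 8S, the ketone reacting far faster than the methyl ester at −78 °C.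

Step 13
Reactants: 22 the tertiary allylic alcohol from step 12
Product: 23 methyl (3R)-3-{(2R)-2-[(tert-butyldimethylsilyl)oxy]-2-[(2R,5S)-5-[(2S)-2-hydroxybut-3-en-2-yl]-2-methyloxolan-2-yl]ethyl}-5-[(2S,3S)-3-ethenyl-2-methyloxiran-2-yl]pentanoate
Conditions: L-fructose-derived Shi ketone (30 mol %), KHSO5 (as the triple salt 2KHSO5·KHSO4·K2SO4), K2CO3, Bu4NHSO4, MeCN/CH2(OMe)2/aq. Na2B4O7–EDTA, 0 °C
Reagents that add atoms: potassium peroxymonosulfate ([K+].[O-]S(=O)(=O)OO)
Why: Shi asymmetric epoxidation, in which the chiral dioxirane reacts through a spiro transition state with the electron-rich E-trisubstituted alkene of the diene while the two monosubstituted vinyl groups are spared, and the L-fructose-derived ketone should deliver oxygen to the face that gives the 4S,5S-epoxide (reagent control).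

Step 14
Reactants: 23 the 4S,5S vinyl epoxide ester from step 13
Product: 25 (4R,7R)-4-{(2R)-2-[(tert-butyldimethylsilyl)oxy]-2-[(2R,5S)-5-[(2S)-2-hydroxybut-3-en-2-yl]-2-methyloxolan-2-yl]ethyl}-7-[(1S)-1-hydroxyprop-2-en-1-yl]-7-methyloxepan-2-one, via lithium epoxy carboxylate 24 (not isolated)
Conditions: LiOH, THF/MeOH/H2O, 0 → 25 °C; aq. KHSO4 to pH 4, extraction; CSA (10 mol %), CH2Cl2 (2 mM), 0 °C
Reagents that add atoms: lithium hydroxide ([Li+].[OH-])
Why: After saponification, acid-catalysed intramolecular epoxide opening by the carboxylic acid should proceed in the 7-exo-tet mode at the tertiary carbon C4 with inversion (4S to 4R), favoured over 8-endo attack at the allylic carbon C5, and leaves the C5 oxygen with its configuration (5S) as the free allylic alcohol.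

Step 15
Reactants: 25 the seco hydroxy lactone from step 14
Product: 26 (1R,4R,5S,8S,9S,12R,13R)-13-[(tert-butyldimethylsilyl)oxy]-5,8-dihydroxy-9,12-epoxy-17-norcembr-6-en-16,4-olide (fourteen-membered ring, new C6=C7 alkene, E/Z not defined)
Conditions: second-generation Grubbs catalyst RuCl2(=CHPh)(H2IMes)(PCy3) (10 mol %), 1,4-benzoquinone (20 mol %), CH2Cl2 (1 mM), 40 °C
Reagents that add atoms: none
Why: Ring-closing metathesis of the two monosubstituted allylic-alcohol alkenes closes the fourteen-membered carbocycle at C6=C7 with loss of ethene, the lactone and oxolane rings restricting the chain, and no stereocentre is formed.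

Step 16
Reactants: 26 the macrocyclic alkene from step 15
Product: 27 (1R,4R,5S,8S,9S,12R,13R)-13-[(tert-butyldimethylsilyl)oxy]-5,8-dihydroxy-9,12-epoxy-17-norcembran-16,4-olide
Conditions: H2 (1 atm), PtO2, EtOAc, 25 °C
Reagents that add atoms: none
Why: Heterogeneous hydrogenation of the only C=C bond over platinum should saturate C6–C7 without hydrogenolysis of the allylic C–O bonds.

Step 17
Reactants: 27 the saturated macrocyclic lactone from step 16
Product: 30 (1R,4R,5S,8S,9S,12R,13R)-13-[(tert-butyldimethylsilyl)oxy]-5,8-dihydroxy-9,12-epoxycembr-15(17)-en-16,4-olide, via Mannich base 28 (not isolated), via ammonium iodide 29 (not isolated)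
Conditions: LiN(i-Pr)2 (3.5 equiv), THF, −78 °C; CH2=NMe2+ I−, −78 → 0 °C; aq. NH4Cl; then MeI, MeOH, 25 °C; then aq. NaHCO3/CH2Cl2, 25 °C
Reagents that add atoms: Eschenmoser's salt (C=[N+](C)C.[I-])
Why: Lactone α-methylenation by the Eschenmoser protocol, in which the lithium enolate at C15 (the only enolisable position, the two hydroxyl groups being carried as lithium alkoxides) undergoes a Mannich reaction and quaternisation followed by base-induced elimination gives the exocyclic alkene.

Step 18
Reactants: 30 the α-methylene lactone silyl ether from step 17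
Product: 31 (1R,4R,5S,8S,9S,12R,13R)-5,8,13-trihydroxy-9,12-epoxycembr-15(17)-en-16,4-olide
Conditions: HF·pyridine, pyridine/THF, 0 → 25 °C
Reagents that add atoms: none
Why: Fluoride-mediated desilylation under buffered acidic conditions should free O13 without transesterifying the lactone or adding to the methylene lactone.

Step 19
Reactants: 31 the triol from step 18
Product: 32 target
Conditions: Ac2O, pyridine, DMAP (5 mol %), CH2Cl2, 0 → 25 °C
Reagents that add atoms: acetic anhydride (CC(=O)OC(C)=O)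
Why: DMAP-catalysed acetylation should esterify the two secondary alcohols (O5, O13) while the hindered tertiary alcohol at C8 stays free under these mild conditions.

Compound list
1 | 2,4-dimethylfuran | Cc1cc(C)co1 | starting material
2 | 2,2,2-trifluoroethyl prop-2-enoate | C=CC(=O)OCC(F)(F)F | starting material
3 | 2,2,2-trifluoroethyl (1S,2S,4S)-1,5-dimethyl-7-oxabicyclo[2.2.1]hept-5-ene-2-carboxylate (endo) | C[C@@]12O[C@@H](C[C@@H]1C(=O)OCC(F)(F)F)C(C)=C2 | intermediate
4 | 2,2,2-trifluoroethyl (1R,2S,4S,5R,6S)-5,6-dihydroxy-1,5-dimethyl-7-oxabicyclo[2.2.1]heptane-2-carboxylate (exo,exo-diol) | C[C@@]12O[C@@H](C[C@@H]1C(=O)OCC(F)(F)F)[C@](C)(O)[C@@H]2O | intermediate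
5 | (1R,2S,4S,5R,6S)-5,6-dihydroxy-1,5-dimethyl-7-oxabicyclo[2.2.1]heptane-2-carboxylic acid | C[C@@]12O[C@@H](C[C@@H]1C(=O)O)[C@](C)(O)[C@@H]2O | intermediate
6 | (1R,2S,3R,4S)-1,3-dimethyl-7-oxabicyclo[2.2.1]heptane-2,3-diol | C[C@@]12O[C@@H](CC1)[C@](C)(O)[C@@H]2O | intermediate
7 | (2R,5S)-5-acetyl-2-methyloxolane-2-carbaldehyde | O=C[C@@]1(C)CC[C@H](O1)C(C)=O | intermediate
8 | (4-bromobut-1-yn-1-yl)trimethylsilane | C[Si](C)(C)C#CCCBr | starting material
9 | (5S)-5-{[(1S,2R,5S)-5-methyl-2-(propan-2-yl)cyclohexyl]oxy}furan-2(5H)-one | O=C1C=C[C@@H](O[C@H]2C[C@@H](C)CC[C@@H]2C(C)C)O1 | starting material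
10 | [4-(trimethylsilyl)but-3-yn-1-yl]magnesium bromide | C[Si](C)(C)C#CCC[Mg]Br | intermediate
11 | (4S,5S)-5-{[(1S,2R,5S)-5-methyl-2-(propan-2-yl)cyclohexyl]oxy}-4-[4-(trimethylsilyl)but-3-yn-1-yl]oxolan-2-one | C[Si](C)(C)C#CCC[C@@H]1[C@@H](O[C@H]2C[C@@H](C)CC[C@@H]2C(C)C)OC(=O)C1 | intermediate
12 | potassium (3S)-3-(hydroxymethyl)hept-6-ynoate | C#CCC[C@H](CO)CC(=O)[O-].[K+] | intermediate
13 | (4S)-4-(but-3-yn-1-yl)oxolan-2-one | C#CCC[C@@H]1COC(=O)C1 | intermediate
14 | dimethyl{(1E)-2-methyl-4-[(3S)-5-oxooxolan-3-yl]but-1-en-1-yl}alumane | C[Al](C)/C=C(\C)CC[C@@H]1COC(=O)C1 | intermediate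
15 | (4S)-4-[(3E)-4-iodo-3-methylbut-3-en-1-yl]oxolan-2-one | I/C=C(\C)CC[C@@H]1COC(=O)C1 | intermediate
16 | trimethylsilyl (3S,6E)-7-iodo-3-(iodomethyl)-6-methylhept-6-enoate | I/C=C(\C)CC[C@H](CI)CC(=O)O[Si](C)(C)C | intermediate
17 | methyl (3S,6E)-7-iodo-3-(iodomethyl)-6-methylhept-6-enoate | I/C=C(\C)CC[C@H](CI)CC(=O)OC | intermediate
18 | methyl (3S,6E)-3-(iodomethyl)-6-methylnona-6,8-dienoate | C=C/C=C(\C)CC[C@H](CI)CC(=O)OC | intermediate
19 | [(2S,5E)-2-(2-methoxy-2-oxoethyl)-5-methylocta-5,7-dien-1-yl]zinc iodide | C=C/C=C(\C)CC[C@H](C[Zn]I)CC(=O)OC | intermediate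
20 | methyl (3R,6E)-3-{(2R)-2-[(2R,5S)-5-acetyl-2-methyloxolan-2-yl]-2-hydroxyethyl}-6-methylnona-6,8-dienoate | C=C/C=C(\C)CC[C@@H](CC(=O)OC)C[C@@H](O)[C@@]1(C)CC[C@H](O1)C(C)=O | intermediate
21 | methyl (3R,6E)-3-{(2R)-2-[(2R,5S)-5-acetyl-2-methyloxolan-2-yl]-2-[(tert-butyldimethylsilyl)oxy]ethyl}-6-methylnona-6,8-dienoate | C=C/C=C(\C)CC[C@@H](CC(=O)OC)C[C@@H](O[Si](C)(C)C(C)(C)C)[C@@]1(C)CC[C@H](O1)C(C)=O | intermediate
22 | methyl (3R,6E)-3-{(2R)-2-[(tert-butyldimethylsilyl)oxy]-2-[(2R,5S)-5-[(2S)-2-hydroxybut-3-en-2-yl]-2-methyloxolan-2-yl]ethyl}-6-methylnona-6,8-dienoate | C=C/C=C(\C)CC[C@@H](CC(=O)OC)C[C@@H](O[Si](C)(C)C(C)(C)C)[C@@]1(C)CC[C@H](O1)[C@@](C)(O)C=C | intermediate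
23 | methyl (3R)-3-{(2R)-2-[(tert-butyldimethylsilyl)oxy]-2-[(2R,5S)-5-[(2S)-2-hydroxybut-3-en-2-yl]-2-methyloxolan-2-yl]ethyl}-5-[(2S,3S)-3-ethenyl-2-methyloxiran-2-yl]pentanoate | C=C[C@@H]1O[C@@]1(C)CC[C@@H](CC(=O)OC)C[C@@H](O[Si](C)(C)C(C)(C)C)[C@@]2(C)CC[C@H](O2)[C@@](C)(O)C=C | intermediate
24 | lithium carboxylate of 23 (lithium (3R)-…-5-[(2S,3S)-3-ethenyl-2-methyloxiran-2-yl]pentanoate) | C=C[C@@H]1O[C@@]1(C)CC[C@@H](CC(=O)[O-])C[C@@H](O[Si](C)(C)C(C)(C)C)[C@@]2(C)CC[C@H](O2)[C@@](C)(O)C=C.[Li+] | intermediate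
25 | (4R,7R)-4-{(2R)-2-[(tert-butyldimethylsilyl)oxy]-2-[(2R,5S)-5-[(2S)-2-hydroxybut-3-en-2-yl]-2-methyloxolan-2-yl]ethyl}-7-[(1S)-1-hydroxyprop-2-en-1-yl]-7-methyloxepan-2-one | C=C[C@H](O)[C@@]1(C)CC[C@H](C[C@@H](O[Si](C)(C)C(C)(C)C)[C@@]2(C)CC[C@H](O2)[C@@](C)(O)C=C)CC(=O)O1 | intermediate
26 | (1R,4R,5S,8S,9S,12R,13R)-13-[(tert-butyldimethylsilyl)oxy]-5,8-dihydroxy-9,12-epoxy-17-norcembr-6-en-16,4-olide (E/Z not defined) | C1C(=O)O[C@]2(C)CC[C@@H]1C[C@@H](O[Si](C)(C)C(C)(C)C)[C@@]1(C)CC[C@H](O1)[C@@](C)(O)C=C[C@@H]2O | intermediate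
27 | (1R,4R,5S,8S,9S,12R,13R)-13-[(tert-butyldimethylsilyl)oxy]-5,8-dihydroxy-9,12-epoxy-17-norcembran-16,4-olide | C1C(=O)O[C@]2(C)CC[C@@H]1C[C@@H](O[Si](C)(C)C(C)(C)C)[C@@]1(C)CC[C@H](O1)[C@@](C)(O)CC[C@@H]2O | intermediate
28 | 15-[(dimethylamino)methyl] derivative of 27 (both C15 epimers) | CN(C)CC1C(=O)O[C@]2(C)CC[C@@H]1C[C@@H](O[Si](C)(C)C(C)(C)C)[C@@]1(C)CC[C@H](O1)[C@@](C)(O)CC[C@@H]2O | intermediate
29 | trimethylammonium iodide of 28 | C[N+](C)(C)CC1C(=O)O[C@]2(C)CC[C@@H]1C[C@@H](O[Si](C)(C)C(C)(C)C)[C@@]1(C)CC[C@H](O1)[C@@](C)(O)CC[C@@H]2O.[I-] | intermediate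
30 | (1R,4R,5S,8S,9S,12R,13R)-13-[(tert-butyldimethylsilyl)oxy]-5,8-dihydroxy-9,12-epoxycembr-15(17)-en-16,4-olide | C=C1C(=O)O[C@]2(C)CC[C@@H]1C[C@@H](O[Si](C)(C)C(C)(C)C)[C@@]1(C)CC[C@H](O1)[C@@](C)(O)CC[C@@H]2O | intermediate
31 | (1R,4R,5S,8S,9S,12R,13R)-5,8,13-trihydroxy-9,12-epoxycembr-15(17)-en-16,4-olide | C=C1C(=O)O[C@]2(C)CC[C@@H]1C[C@@H](O)[C@@]1(C)CC[C@H](O1)[C@@](C)(O)CC[C@@H]2O | intermediate
32 | 5,13-di-O-acetate of 31 | C=C1C(=O)O[C@]2(C)CC[C@@H]1C[C@@H](OC(C)=O)[C@@]1(C)CC[C@H](O1)[C@@](C)(O)CC[C@@H]2OC(C)=O | target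

Total step count: 19 steps.
Longest linear sequence: 15 steps (steps 5–19, from 8 and 9); the furan branch (steps 1–4) joins at step 10.

Steps most likely to fail

Step 1. What may go wrong: the very electron-rich furan can react with the strongly activated acrylate by a stepwise Friedel–Crafts-type conjugate addition at its free α-position, the adduct can revert or open under the Lewis acid, and any leakage into the regioisomeric adduct lowers the enantiomeric purity after the carboxyl group is removed. Fallback, setting out from 1 and coming back at 5: the dienophile is changed to 3-acryloyl-1,3-oxazolidin-2-one, bound by two-point chelation to a milder divalent copper catalyst, Cu(SbF6)2 with 2,2-bis[(4S)-4-tert-butyl-4,5-dihydrooxazol-2-yl]propane, in CH2Cl2 at −78 °C, which should give the imide cycloadduct F1. Dihydroxylation with OsO4/NMO should then give the diol imide F2, and LiOH/H2O2 cleaves the imide to the diol acid 5.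

Step 10. What may go wrong: the two faces of the α-quaternary aldehyde may be differentiated poorly if chelation is incomplete, the alkylzinc iodide may add slowly, and the new alkoxide may lactonise onto the methyl ester. Fallback, setting out from 18 and coming back at 20: substrate control is replaced by reagent control. Iodine–zinc exchange of 18 with Et2Zn (CuI cat., then removal of the volatiles) should give the dialkylzinc F3, which is added to 7 in toluene at −20 °C in the presence of Ti(OiPr)4 and (1S,2S)-N,N'-bis(trifluoromethylsulfonyl)cyclohexane-1,2-diamine (catalytic asymmetric dialkylzinc addition) to give 20.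

Step 14. What may go wrong: the protonated vinyl epoxide may ionise at the allylic carbon C5 (attack there, allylic transposition or hydride shift), and the seven-membered ring may close slowly in an open chain. Fallback, setting out from 23 and coming back at 27: the epoxide is opened only after the macrocycle is closed and the adjacent alkene is removed. Ring-closing metathesis of 23 (second-generation Grubbs catalyst RuCl2(=CHPh)(H2IMes)(PCy3), CH2Cl2, 40 °C) should give the macrocyclic epoxy alkene F4, and Et3SiOTf/2,6-lutidine converts its tertiary alcohol into the bis-silyl ether F5, so that O8 cannot open the epoxide. Diimide reduction (2-nitrobenzenesulfonohydrazide, Et3N) gives the saturated epoxy ester F6 and LiOH the lithium carboxylate F7. Acidification and CSA then close the lactone transannularly at the now non-allylic tertiary carbon C4 to give the lactone silyl ether F8, and PPTS in MeOH removes the triethylsilyl group to give 27.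

Further compounds
F1 | step 1 | 3-{[(1S,2S,4S)-1,5-dimethyl-7-oxabicyclo[2.2.1]hept-5-en-2-yl]carbonyl}-1,3-oxazolidin-2-one | C[C@@]12O[C@@H](C[C@@H]1C(=O)N1CCOC1=O)C(C)=C2
F2 | step 1 | 3-{[(1R,2S,4S,5R,6S)-5,6-dihydroxy-1,5-dimethyl-7-oxabicyclo[2.2.1]heptan-2-yl]carbonyl}-1,3-oxazolidin-2-one | C[C@@]12O[C@@H](C[C@@H]1C(=O)N1CCOC1=O)[C@](C)(O)[C@@H]2O
F3 | step 10 | bis[(2S,5E)-2-(2-methoxy-2-oxoethyl)-5-methylocta-5,7-dien-1-yl]zinc | C=C/C=C(\C)CC[C@H](C[Zn]C[C@@H](CC/C(C)=C/C=C)CC(=O)OC)CC(=O)OC
F4 | step 14 | methyl (1R,4S,5S,8S,9S,12R,13R)-13-[(tert-butyldimethylsilyl)oxy]-4,5:9,12-diepoxy-8-hydroxy-17-norcembr-6-en-16-oate | COC(=O)C[C@H]1C[C@@H](O[Si](C)(C)C(C)(C)C)[C@@]2(C)CC[C@H](O2)[C@@](C)(O)C=C[C@@H]3O[C@@]3(C)CC1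
F5 | step 14 | 8-O-triethylsilyl ether of F4 | COC(=O)C[C@H]1C[C@@H](O[Si](C)(C)C(C)(C)C)[C@@]2(C)CC[C@H](O2)[C@@](C)(O[Si](CC)(CC)CC)C=C[C@@H]3O[C@@]3(C)CC1
F6 | step 14 | 6,7-dihydro derivative of F5 | COC(=O)C[C@H]1C[C@@H](O[Si](C)(C)C(C)(C)C)[C@@]2(C)CC[C@H](O2)[C@@](C)(O[Si](CC)(CC)CC)CC[C@@H]3O[C@@]3(C)CC1
F7 | step 14 | lithium carboxylate of F6 | [Li+].[O-]C(=O)C[C@H]1C[C@@H](O[Si](C)(C)C(C)(C)C)[C@@]2(C)CC[C@H](O2)[C@@](C)(O[Si](CC)(CC)CC)CC[C@@H]3O[C@@]3(C)CC1
F8 | step 14 | 8-O-triethylsilyl ether of 27 | C1C(=O)O[C@]2(C)CC[C@@H]1C[C@@H](O[Si](C)(C)C(C)(C)C)[C@@]1(C)CC[C@H](O1)[C@@](C)(O[Si](CC)(CC)CC)CC[C@@H]2O
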